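**Retrosynthetic overview**
- Both rings are closed in the last operation, in one pot: RCM of a C8 2-(bromomethyl)acrylate with the C7 vinyl group gives the butenolide (lactone ring first); indium-mediated intramolecular Barbier allylation of the C5/C6 ketoaldehyde then forges C6–C7 (ten-membered ring second) and sets C6 and C7.
- The acyclic precursor is one linear chain from (S)-β-citronellene (C4 from the chiral pool); its terminal vinyl group becomes the ketoaldehyde through a masked diol.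
- C10 comes from Sharpless epoxidation and hydride opening; C8 and C9 from a Brown alkoxyallylboration that also adds C7; the two esters from Steglich couplings.

Assumption: (S)-β-citronellene, allyl methoxymethyl ether, (E)-3-methylpent-2-enoic acid (pure E) and 2-(bromomethyl)acrylic acid are bought as such.
Assumption: the carbinol made in step 4 (the later C5 ketone) is carried as an about 1:1 epimer mixture; the SMILES leave it undefined.
Atom labels C1–C13 are the germacrane positions of the target: C8 lactone carbinol, C7 ring fusion, C6 free carbinol, C5 ketone, C4 and C10 methyl-bearing carbons, C9 acyloxy carbon.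

**Step 1**
Reactants: 1 (S)-β-citronellene [(3S)-3,7-dimethylocta-1,6-diene]
Product: 2 (2E,6S)-2,6-dimethylocta-2,7-dien-1-ol
Conditions: SeO2 (5 mol%), salicylic acid (10 mol%), t-BuOOH, CH2Cl2, rt
Reagents that add atoms: tert-butyl hydroperoxide, CC(C)(C)OO
Why: SeO2-catalysed allylic oxidation (ene reaction then [2,3]-shift, Riley/Sharpless type) attacks only the trisubstituted alkene and gives the (E)-allylic alcohol; no stereocentre is formed or touched.

**Step 2**
Reactants: 2 (2E,6S)-2,6-dimethylocta-2,7-dien-1-ol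
Product: 3 [(2S,3S)-2-methyl-3-[(3S)-3-methylpent-4-en-1-yl]oxiran-2-yl]methanol
Conditions: Ti(OiPr)4 (10 mol%), L-(+)-DIPT (12 mol%), t-BuOOH, 4 Å MS, CH2Cl2, −20 °C
Reagents that add atoms: tert-butyl hydroperoxide, CC(C)(C)OO
Why: Katsuki–Sharpless asymmetric epoxidation of the (E)-2-methyl allylic alcohol with L-(+)-tartrate gives the (2S,3S)-epoxide, which fixes the later C10 carbinol; the isolated vinyl group is inert.

**Step 3**
Reactants: 3 [(2S,3S)-2-methyl-3-[(3S)-3-methylpent-4-en-1-yl]oxiran-2-yl]methanol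
Product: 4 (2R,3S)-2-methyl-3-[(3S)-3-methylpent-4-en-1-yl]oxirane-2-carbaldehyde
Conditions: TEMPO (10 mol%), PhI(OAc)2, CH2Cl2, rt
Reagents that add atoms: none
Why: TEMPO/PhI(OAc)2 (oxoammonium) oxidation turns the primary epoxy alcohol into the non-enolisable epoxy aldehyde without touching epoxide or alkene.

**Step 4**
Reactants: 4 (2R,3S)-2-methyl-3-[(3S)-3-methylpent-4-en-1-yl]oxirane-2-carbaldehyde
Product: 5 (2R,3S)-3-[(3S)-4,5-dihydroxy-3-methylpentyl]-2-methyloxirane-2-carbaldehyde (both epimers at the new carbinol)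
Conditions: OsO4 (2 mol%), NMO, acetone/H2O, rt
Reagents that add atoms: N-methylmorpholine N-oxide, C[N+]1([O-])CCOCC1; water, O
Why: Upjohn dihydroxylation of the only alkene masks the future C5/C6 ketoaldehyde as a diol; the new carbinol forms unselectively and is oxidised away in step 12.

**Step 5**
Reactants: 5 (2R,3S)-3-[(3S)-4,5-dihydroxy-3-methylpentyl]-2-methyloxirane-2-carbaldehyde
Product: 6 (2R,3S)-3-[(3S)-4,5-bis(tert-butyldimethylsilyloxy)-3-methylpentyl]-2-methyloxirane-2-carbaldehyde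
Conditions: TBSCl, imidazole, DMF, rt
Reagents that add atoms: tert-butyldimethylsilyl chloride, CC(C)(C)[Si](C)(C)Cl
Why: Silylation protects both diol oxygens with a fluoride-labile group that is orthogonal to the MOM ether introduced next.

**Step 6**
Reactants: 6 (2R,3S)-3-[(3S)-4,5-bis(tert-butyldimethylsilyloxy)-3-methylpentyl]-2-methyloxirane-2-carbaldehyde; 7 allyl methoxymethyl ether
Product: 9 (1S,2R)-1-[(2S,3S)-3-[(3S)-4,5-bis(tert-butyldimethylsilyloxy)-3-methylpentyl]-2-methyloxiran-2-yl]-2-(methoxymethoxy)but-3-en-1-ol, via (Z)-[3-(methoxymethoxy)allyl]bis(isopinocampheyl)borane 8 (not isolated)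
Conditions: 7, s-BuLi, THF, −78 °C; (−)-Ipc2BOMe; BF3·OEt2; 6, −78 °C; NaOAc aq., H2O2, rt
Reagents that add atoms: none
Why: Brown alkoxyallylboration: the closed chair transition state of the (Z)-γ-alkoxyallylborane gives the syn C8/C9 pair, and the Ipc ligands from (+)-α-pinene (reagent control) deliver the (8R,9S) configuration while adding C7, C8 and the vinyl group.

**Step 7**
Reactants: 9 (1S,2R)-1-[(2S,3S)-3-[(3S)-4,5-bis(tert-butyldimethylsilyloxy)-3-methylpentyl]-2-methyloxiran-2-yl]-2-(methoxymethoxy)but-3-en-1-ol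
Product: 10 (3R,4S,5R,9S)-10,11-bis(tert-butyldimethylsilyloxy)-3-(methoxymethoxy)-5,9-dimethylundec-1-ene-4,5-diol
Conditions: LiAlH4, THF, 0 °C; then H2O
Reagents that add atoms: none
Why: Hydride opening of the 2,3-epoxy alcohol is an SN2 attack at the secondary carbon C1 (C10 is quaternary), so the C10–O bond and its configuration survive and give the (10R) tertiary alcohol.

**Step 8**
Reactants: 10 (3R,4S,5R,9S)-10,11-bis(tert-butyldimethylsilyloxy)-3-(methoxymethoxy)-5,9-dimethylundec-1-ene-4,5-diol; 11 (2E)-3-methylpent-2-enoic acid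
Product: 12 (3R,4S,5R,9S)-10,11-bis(tert-butyldimethylsilyloxy)-5-hydroxy-3-(methoxymethoxy)-5,9-dimethylundec-1-en-4-yl (2E)-3-methylpent-2-enoate
Conditions: DIC, DMAP, CH2Cl2, 0 °C to rt
Reagents that add atoms: none
Why: Steglich esterification acylates the only secondary hydroxyl (C9) while the tertiary C10 hydroxyl stays free; no stereocentre changes.

**Step 9**
Reactants: 12 (3R,4S,5R,9S)-10,11-bis(tert-butyldimethylsilyloxy)-5-hydroxy-3-(methoxymethoxy)-5,9-dimethylundec-1-en-4-yl (2E)-3-methylpent-2-enoate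
Product: 13 (3R,4S,5R,9S)-10,11-bis(tert-butyldimethylsilyloxy)-3,5-dihydroxy-5,9-dimethylundec-1-en-4-yl (2E)-3-methylpent-2-enoate
Conditions: Me2BBr, CH2Cl2, −78 °C; NaHCO3 aq.
Reagents that add atoms: none
Why: Guindon acetal cleavage: Me2BBr ionises the MOM acetal at its O–CH2 bond (C8–O untouched, retention) and leaves silyl ethers, esters and alkenes intact.

**Step 10**
Reactants: 13 (3R,4S,5R,9S)-10,11-bis(tert-butyldimethylsilyloxy)-3,5-dihydroxy-5,9-dimethylundec-1-en-4-yl (2E)-3-methylpent-2-enoate; 14 2-(bromomethyl)prop-2-enoic acid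
Product: 15 (3R,4S,5R,9S)-3-{[2-(bromomethyl)prop-2-enoyl]oxy}-10,11-bis(tert-butyldimethylsilyloxy)-5-hydroxy-5,9-dimethylundec-1-en-4-yl (2E)-3-methylpent-2-enoate
Conditions: DIC, DMAP (10 mol%), CH2Cl2, 0 °C
Reagents that add atoms: none
Why: Steglich esterification of the freed allylic C8 hydroxyl installs the future C11–C13 unit; low temperature and catalytic DMAP limit acyl migration and N-alkylation by the allylic bromide.

**Step 11**
Reactants: 15 (3R,4S,5R,9S)-3-{[2-(bromomethyl)prop-2-enoyl]oxy}-10,11-bis(tert-butyldimethylsilyloxy)-5-hydroxy-5,9-dimethylundec-1-en-4-yl (2E)-3-methylpent-2-enoate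
Product: 16 (3R,4S,5R,9S)-3-{[2-(bromomethyl)prop-2-enoyl]oxy}-5,10,11-trihydroxy-5,9-dimethylundec-1-en-4-yl (2E)-3-methylpent-2-enoate
Conditions: HF aq. (48%), MeCN, 0 °C
Reagents that add atoms: none
Why: Fluoride-driven desilylation (Si–F bond formation) frees the diol under amine-free conditions that spare the allylic bromide and both esters.

**Step 12**
Reactants: 16 (3R,4S,5R,9S)-3-{[2-(bromomethyl)prop-2-enoyl]oxy}-5,10,11-trihydroxy-5,9-dimethylundec-1-en-4-yl (2E)-3-methylpent-2-enoate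
Product: 17 (3R,4S,5R,9S)-3-{[2-(bromomethyl)prop-2-enoyl]oxy}-5-hydroxy-5,9-dimethyl-10,11-dioxoundec-1-en-4-yl (2E)-3-methylpent-2-enoate
Conditions: IBX, DMSO/THF, rt
Reagents that add atoms: none
Why: IBX (hypervalent-iodine oxidation) oxidises both carbinols of the terminal 1,2-diol without C–C cleavage, and the base-free medium protects the enolisable C4 centre.

**Step 13**
Reactants: 17 (3R,4S,5R,9S)-3-{[2-(bromomethyl)prop-2-enoyl]oxy}-5-hydroxy-5,9-dimethyl-10,11-dioxoundec-1-en-4-yl (2E)-3-methylpent-2-enoate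
Product: 19 CNP0197047.1, via bromomethylbutenolide ketoaldehyde 18 (not isolated)
Conditions: second-generation Hoveyda–Grubbs catalyst (7 mol%), CH2Cl2 (5 mM), 40 °C; then In powder, DMF, rt, slow addition (1 mM); NH4Cl aq.
Reagents that add atoms: none
Why: Proposed new method: RCM of the 2-(bromomethyl)acrylate with the C7 vinyl group closes the butenolide, then indium inserts into the allylic C–Br bond and the ring-locked allylindium adds through its γ-carbon C7 to the tethered aldehyde carbon C6 in a chair Zimmerman–Traxler transition state (anti addition gives 6S, attack on the lactone face opposite the C8–C9 bond gives the trans-fused 7S centre, the double bond moves to the exocyclic position); the closest known reaction types are Barbier allylation of aldehydes with 3-(bromomethyl)furan-2(5H)-one, indium-mediated mono-allylation of 1,2-dicarbonyls and Barbier/Nozaki–Hiyama–Kishi macrocyclisation to ten-membered germacranolides.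

**Compound list**
1 | (S)-β-citronellene, (3S)-3,7-dimethylocta-1,6-diene | C=C[C@@H](C)CCC=C(C)C | starting material
2 | (2E,6S)-2,6-dimethylocta-2,7-dien-1-ol | C=C[C@@H](C)CC/C=C(\C)CO | intermediate
3 | [(2S,3S)-2-methyl-3-[(3S)-3-methylpent-4-en-1-yl]oxiran-2-yl]methanol | C=C[C@@H](C)CC[C@@H]1O[C@@]1(C)CO | intermediate
4 | (2R,3S)-2-methyl-3-[(3S)-3-methylpent-4-en-1-yl]oxirane-2-carbaldehyde | C=C[C@@H](C)CC[C@@H]1O[C@@]1(C)C=O | intermediate
5 | (2R,3S)-3-[(3S)-4,5-dihydroxy-3-methylpentyl]-2-methyloxirane-2-carbaldehyde (both carbinol epimers) | OCC(O)[C@@H](C)CC[C@@H]1O[C@@]1(C)C=O | intermediate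
6 | (2R,3S)-3-[(3S)-4,5-bis(tert-butyldimethylsilyloxy)-3-methylpentyl]-2-methyloxirane-2-carbaldehyde | CC(C)(C)[Si](C)(C)OCC(O[Si](C)(C)C(C)(C)C)[C@@H](C)CC[C@@H]1O[C@@]1(C)C=O | intermediate
7 | allyl methoxymethyl ether, 3-(methoxymethoxy)prop-1-ene | C=CCOCOC | starting material
8 | (Z)-[3-(methoxymethoxy)allyl]bis(isopinocampheyl)borane, Ipc from (+)-α-pinene | COCO/C=C\CB([C@@H]1C[C@@H]2C[C@H]([C@H]1C)C2(C)C)[C@@H]1C[C@@H]2C[C@H]([C@H]1C)C2(C)C | intermediate (not isolated)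
9 | (1S,2R)-1-[(2S,3S)-3-[(3S)-4,5-bis(tert-butyldimethylsilyloxy)-3-methylpentyl]-2-methyloxiran-2-yl]-2-(methoxymethoxy)but-3-en-1-ol | CC(C)(C)[Si](C)(C)OCC(O[Si](C)(C)C(C)(C)C)[C@@H](C)CC[C@@H]1O[C@@]1(C)[C@@H](O)[C@H](OCOC)C=C | intermediate
10 | (3R,4S,5R,9S)-10,11-bis(tert-butyldimethylsilyloxy)-3-(methoxymethoxy)-5,9-dimethylundec-1-ene-4,5-diol | CC(C)(C)[Si](C)(C)OCC(O[Si](C)(C)C(C)(C)C)[C@@H](C)CCC[C@@](C)(O)[C@@H](O)[C@H](OCOC)C=C | intermediate
11 | (2E)-3-methylpent-2-enoic acid | CC/C(C)=C/C(=O)O | starting material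
12 | (3R,4S,5R,9S)-10,11-bis(tert-butyldimethylsilyloxy)-5-hydroxy-3-(methoxymethoxy)-5,9-dimethylundec-1-en-4-yl (2E)-3-methylpent-2-enoate | CC(C)(C)[Si](C)(C)OCC(O[Si](C)(C)C(C)(C)C)[C@@H](C)CCC[C@@](C)(O)[C@@H](OC(=O)/C=C(\C)CC)[C@H](OCOC)C=C | intermediate
13 | (3R,4S,5R,9S)-10,11-bis(tert-butyldimethylsilyloxy)-3,5-dihydroxy-5,9-dimethylundec-1-en-4-yl (2E)-3-methylpent-2-enoate | CC(C)(C)[Si](C)(C)OCC(O[Si](C)(C)C(C)(C)C)[C@@H](C)CCC[C@@](C)(O)[C@@H](OC(=O)/C=C(\C)CC)[C@H](O)C=C | intermediate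
14 | 2-(bromomethyl)prop-2-enoic acid | C=C(CBr)C(=O)O | starting material
15 | (3R,4S,5R,9S)-3-{[2-(bromomethyl)prop-2-enoyl]oxy}-10,11-bis(tert-butyldimethylsilyloxy)-5-hydroxy-5,9-dimethylundec-1-en-4-yl (2E)-3-methylpent-2-enoate | CC(C)(C)[Si](C)(C)OCC(O[Si](C)(C)C(C)(C)C)[C@@H](C)CCC[C@@](C)(O)[C@@H](OC(=O)/C=C(\C)CC)[C@H](OC(=O)C(=C)CBr)C=C | intermediate
16 | (3R,4S,5R,9S)-3-{[2-(bromomethyl)prop-2-enoyl]oxy}-5,10,11-trihydroxy-5,9-dimethylundec-1-en-4-yl (2E)-3-methylpent-2-enoate | OCC(O)[C@@H](C)CCC[C@@](C)(O)[C@@H](OC(=O)/C=C(\C)CC)[C@H](OC(=O)C(=C)CBr)C=C | intermediate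
17 | (3R,4S,5R,9S)-3-{[2-(bromomethyl)prop-2-enoyl]oxy}-5-hydroxy-5,9-dimethyl-10,11-dioxoundec-1-en-4-yl (2E)-3-methylpent-2-enoate | O=CC(=O)[C@@H](C)CCC[C@@](C)(O)[C@@H](OC(=O)/C=C(\C)CC)[C@H](OC(=O)C(=C)CBr)C=C | intermediate
18 | (1S,2R,6S)-1-[(2R)-4-(bromomethyl)-5-oxo-2,5-dihydrofuran-2-yl]-2-hydroxy-2,6-dimethyl-7,8-dioxooctyl (2E)-3-methylpent-2-enoate | O=CC(=O)[C@@H](C)CCC[C@@](C)(O)[C@@H](OC(=O)/C=C(\C)CC)[C@@H]1OC(=O)C(CBr)=C1 | intermediate (not isolated)
19 | CNP0197047.1, (3aS,4S,6S,10R,11S,11aR)-4,10-dihydroxy-6,10-dimethyl-3-methylidene-2,5-dioxododecahydrocyclodeca[b]furan-11-yl (2E)-3-methylpent-2-enoate | C=C1C(=O)O[C@@H]2[C@@H]1[C@H](O)C(=O)[C@@H](C)CCC[C@@](C)(O)[C@H]2OC(=O)/C=C(\C)CC | target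

**Totals**
Total step count: 13. Longest linear sequence: 13 steps, from (S)-β-citronellene.

**Three steps most likely to fail**

Step 13 (one-pot double ring closure): the macro-allylation may give oligomers, attack through the CH2 terminus, or the cis-fused epimer, and the free ketoaldehyde may not survive the RCM. The fallback sets out from 16. RCM alone (second-generation Hoveyda–Grubbs catalyst, CH2Cl2, 40 °C) closes the lactone first and gives the isolated bromomethylbutenolide triol F1. Palladium-catalysed Miyaura borylation (Pd2(dba)3, B2pin2, DMSO) replaces bromide by boron and gives the allylboronate F2. IBX then gives the ketoaldehyde boronate F3, which closes the ten-membered ring in dilute toluene by intramolecular allylboration through a metal-free closed chair transition state with the same anti/trans sense. Aqueous work-up returns to the route at 19.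

Step 6 (alkoxyallylboration): BF3 may open or rearrange the epoxy aldehyde, and reagent control may be eroded by the α-stereocentre. The fallback sets out from 6. An Evans syn-glycolate aldol (Bu2BOTf, i-Pr2NEt, (S)-4-benzyl-3-[(methoxymethoxy)acetyl]oxazolidin-2-one) sets C8 and C9 and gives the aldol imide F4. LiBH4 removes the auxiliary and gives the primary alcohol F5. TEMPO/PhI(OAc)2 oxidises only the primary carbinol to the aldehyde F6. Wittig methylenation (Ph3P=CH2, −78 °C) returns to the route at 9.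

Step 12 (diol to ketoaldehyde): over-oxidation, hydrate or oligomer formation, or C4 epimerisation may occur. The fallback sets out from 16. The dibutylstannylene acetal (Bu2SnO, toluene) is oxidised with NBS at the secondary carbinol only and gives the hydroxymethyl ketone F7. Dess–Martin oxidation of this primary α-ketol returns to the route at 17.

**Further compounds**
F1 | step 13 | (1S,2R,6S)-1-[(2R)-4-(bromomethyl)-5-oxo-2,5-dihydrofuran-2-yl]-2,7,8-trihydroxy-2,6-dimethyloctyl (2E)-3-methylpent-2-enoate | OCC(O)[C@@H](C)CCC[C@@](C)(O)[C@@H](OC(=O)/C=C(\C)CC)[C@@H]1OC(=O)C(CBr)=C1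
F2 | step 13 | (1S,2R,6S)-2,7,8-trihydroxy-2,6-dimethyl-1-[(2R)-5-oxo-4-[(4,4,5,5-tetramethyl-1,3,2-dioxaborolan-2-yl)methyl]-2,5-dihydrofuran-2-yl]octyl (2E)-3-methylpent-2-enoate | OCC(O)[C@@H](C)CCC[C@@](C)(O)[C@@H](OC(=O)/C=C(\C)CC)[C@@H]1OC(=O)C(CB2OC(C)(C)C(C)(C)O2)=C1
F3 | step 13 | (1S,2R,6S)-2-hydroxy-2,6-dimethyl-7,8-dioxo-1-[(2R)-5-oxo-4-[(4,4,5,5-tetramethyl-1,3,2-dioxaborolan-2-yl)methyl]-2,5-dihydrofuran-2-yl]octyl (2E)-3-methylpent-2-enoate | O=CC(=O)[C@@H](C)CCC[C@@](C)(O)[C@@H](OC(=O)/C=C(\C)CC)[C@@H]1OC(=O)C(CB2OC(C)(C)C(C)(C)O2)=C1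
F4 | step 6 | (4S)-4-benzyl-3-{(2S,3S)-3-[(2S,3S)-3-[(3S)-4,5-bis(tert-butyldimethylsilyloxy)-3-methylpentyl]-2-methyloxiran-2-yl]-3-hydroxy-2-(methoxymethoxy)propanoyl}-1,3-oxazolidin-2-one | CC(C)(C)[Si](C)(C)OCC(O[Si](C)(C)C(C)(C)C)[C@@H](C)CC[C@@H]1O[C@@]1(C)[C@@H](O)[C@H](OCOC)C(=O)N2[C@@H](Cc3ccccc3)COC2=O
F5 | step 6 | (2R,3S)-3-[(2S,3S)-3-[(3S)-4,5-bis(tert-butyldimethylsilyloxy)-3-methylpentyl]-2-methyloxiran-2-yl]-2-(methoxymethoxy)propane-1,3-diol | CC(C)(C)[Si](C)(C)OCC(O[Si](C)(C)C(C)(C)C)[C@@H](C)CC[C@@H]1O[C@@]1(C)[C@@H](O)[C@H](OCOC)CO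
F6 | step 6 | (2S,3S)-3-[(2S,3S)-3-[(3S)-4,5-bis(tert-butyldimethylsilyloxy)-3-methylpentyl]-2-methyloxiran-2-yl]-3-hydroxy-2-(methoxymethoxy)propanal | CC(C)(C)[Si](C)(C)OCC(O[Si](C)(C)C(C)(C)C)[C@@H](C)CC[C@@H]1O[C@@]1(C)[C@@H](O)[C@H](OCOC)C=O
F7 | step 12 | (3R,4S,5R,9S)-3-{[2-(bromomethyl)prop-2-enoyl]oxy}-5,11-dihydroxy-5,9-dimethyl-10-oxoundec-1-en-4-yl (2E)-3-methylpent-2-enoate | OCC(=O)[C@@H](C)CCC[C@@](C)(O)[C@@H](OC(=O)/C=C(\C)CC)[C@H](OC(=O)C(=C)CBr)C=C
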